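The target (flavanone numbering; doubly primed locants for the 5,7-dihydroxy half) is treated as two 2'-hydroxychalcones joined α to α: C3–C3'' links the two pyranone rings C, and the β-carbons C2 and C2'', each benzylic to a 4-oxygenated ring B, carry the ring oxygens O1 and O1''. A crossed, enantioselective chalcone [2+2] photocycloaddition forms C3–C3'' together with a sacrificial C2–C2'' bond in one operation, giving an all-trans cyclobutane that fixes C3 and C3''. Its precursors are two benzyl-protected chalcones, one with a free 2'-hydroxyl that alone binds the chiral Lewis acid and one with that oxygen capped as a MOM ether. Oxidative scission of C2–C2'', with capture by both ortho-phenols, then closes the two rings C.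

Key step: step 5

Remark on locants: in the cyclobutanes the later flavanone locants C2, C3, C2'' and C3'' are used for the four ring carbons.
Remark on the precursor design: on the phloroglucinol half only the oxygen that becomes O1'' is masked as an acid-labile MOM ether and the other two carry benzyl groups, so that at the ring-opening stage the only free phenols are the two chelated ortho-hydroxyls and no easily oxidised polyphenol meets the oxidant.
Remark on the ligand: the sense of induction of t-Bu-PyBox with an enone as ground-state partner cannot be predicted with certainty; (S,S)-t-Bu-PyBox is written, and the equally available (R,R) antipode would be used if the first adduct proves to be the mirror image.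
Remark on transients: excited states, radical ions and diradicals named in the Why lines are transient species and carry no compound number.

Step 1
Reactants: 1 1-(4-benzyloxy-2-hydroxyphenyl)ethan-1-one; 2 4-(benzyloxy)benzaldehyde
Product: 4 (E)-1-(4-benzyloxy-2-hydroxyphenyl)-3-(4-benzyloxyphenyl)prop-2-en-1-one, via aldol adduct 3 (not isolated)
Conditions: KOH (aq, 3 equiv), EtOH, rt; then 1 M HCl, 0 °C
Reagents that add atoms: none
Why: Claisen–Schmidt condensation, in which the potassium enolate of the methyl ketone adds to the non-enolisable aldehyde and the aldol adduct dehydrates by E1cB to the conjugated (E)-enone while the chelated 2'-phenoxide is a spectator.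

Step 2
Reactants: 5 1-(2,4,6-trihydroxyphenyl)ethan-1-one
Product: 6 1-[2,4-bis(benzyloxy)-6-hydroxyphenyl]ethan-1-one
Conditions: BnBr (2.1 equiv), K2CO3 (2.2 equiv), DMF, rt
Reagents that add atoms: benzyl bromide, BrCc1ccccc1
Why: Williamson ether synthesis, in which the para and one ortho phenol are alkylated while the hydroxyl hydrogen-bonded to the ketone is far less nucleophilic and stays free.

Step 3
Reactants: 6 1-[2,4-bis(benzyloxy)-6-hydroxyphenyl]ethan-1-one
Product: 7 1-[2,4-bis(benzyloxy)-6-(methoxymethoxy)phenyl]ethan-1-one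
Conditions: NaH (1.2 equiv), DMF, 0 °C; then MOMCl (1.3 equiv), 0 °C to rt
Reagents that add atoms: chloromethyl methyl ether, COCCl
Why: Williamson-type O-alkylation of the sodium phenoxide, which caps the one oxygen that could chelate the Lewis acid in step 5 with the only group that is later removed by acid.

Step 4
Reactants: 7 1-[2,4-bis(benzyloxy)-6-(methoxymethoxy)phenyl]ethan-1-one; 2 4-(benzyloxy)benzaldehyde
Product: 9 (E)-1-[2,4-bis(benzyloxy)-6-(methoxymethoxy)phenyl]-3-(4-benzyloxyphenyl)prop-2-en-1-one, via aldol adduct 8 (not isolated)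
Conditions: KOH (aq), EtOH/THF, rt
Reagents that add atoms: none
Why: Claisen–Schmidt condensation, routine for 2,6-dioxygenated acetophenones because the twisted ketone still enolises at its methyl group and the fully capped product cannot cyclise to a flavanone.

Step 5
Reactants: 4 (E)-1-(4-benzyloxy-2-hydroxyphenyl)-3-(4-benzyloxyphenyl)prop-2-en-1-one; 9 (E)-1-[2,4-bis(benzyloxy)-6-(methoxymethoxy)phenyl]-3-(4-benzyloxyphenyl)prop-2-en-1-one
Product: 10 (4-benzyloxy-2-hydroxyphenyl){(1S,2S,3R,4R)-2-[2,4-bis(benzyloxy)-6-(methoxymethoxy)benzoyl]-3,4-bis(4-benzyloxyphenyl)cyclobutyl}methanone (all-trans cyclobutane)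
Conditions: Sc(OTf)3 (10 mol%), (S,S)-t-Bu-PyBox (15 mol%), Ru(bpy)3(PF6)2 (2.5 mol%), 9 (4 equiv), i-PrOAc/MeCN 3:1, degassed, blue LEDs, rt; 4 added over several hours
Reagents that add atoms: none
Why: Proposed new method: only 4 forms the bidentate phenol–carbonyl chelate with PyBox-bound Sc(OTf)3, which lowers its triplet energy enough for energy transfer from photoexcited Ru(bpy)3(PF6)2, so the triplet of bound 4 alone is populated and its β-carbon C2, a benzylic radical centre, adds in Giese fashion to the β-carbon C2'' of ground-state enone 9, leaving a triplet 1,4-diradical with one unpaired electron α to each carbonyl. The closest known reaction type is the Lewis-acid-templated, triplet-sensitised enantioselective [2+2] cycloaddition of 2'-hydroxychalcones with styrenes and dienes, and a second chalcone as the ground-state partner is the new element. The cyclobutane ring is closed stepwise: after intersystem crossing the diradical collapses by radical–radical recombination between C3 and C3'', not by a concerted process. The PyBox ligand shields one face of the chelated enone and so fixes the absolute configuration at C2 in the first bond-forming event; C2'' follows because the two aryl groups avoid each other in that addition (a mismatched diradical can revert), and the planar radical centres C3 and C3'' then join with each aroyl group trans to its neighbours, giving the all-trans ring. The step needs cross- over homo-coupling, head-to-head regiochemistry and face selectivity: the first rests on the MOM cap and twisted carbonyl of 9 (no chelate, no sensitisation), on its excess and on the slow addition of 4, the second on β–β bonding leaving the two best-stabilised radicals, and the third on the ligand.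

Step 6
Reactants: 10 (4-benzyloxy-2-hydroxyphenyl){(1S,2S,3R,4R)-2-[2,4-bis(benzyloxy)-6-(methoxymethoxy)benzoyl]-3,4-bis(4-benzyloxyphenyl)cyclobutyl}methanone
Product: 11 (4-benzyloxy-2-hydroxyphenyl){(1S,2S,3R,4R)-2-[2,4-bis(benzyloxy)-6-hydroxybenzoyl]-3,4-bis(4-benzyloxyphenyl)cyclobutyl}methanone
Conditions: HCl (cat.), MeOH/THF, 45 °C
Reagents that add atoms: none
Why: Acid-catalysed acetal exchange removes only the MOM ether (aryl benzyl ethers are inert), and because the all-trans cyclobutane is the thermodynamic isomer any enolisation at C3 or C3'' returns the same configuration.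

Step 7
Reactants: 11 (4-benzyloxy-2-hydroxyphenyl){(1S,2S,3R,4R)-2-[2,4-bis(benzyloxy)-6-hydroxybenzoyl]-3,4-bis(4-benzyloxyphenyl)cyclobutyl}methanone
Product: 12 (2S,3R)-7-(benzyloxy)-3-[(2S,3R)-5,7-bis(benzyloxy)-2-(4-benzyloxyphenyl)-4-oxochroman-3-yl]-2-(4-benzyloxyphenyl)chroman-4-one
Conditions: (4-BrC6H4)3N(SbCl6) (2.2 equiv), 2,6-di-tert-butylpyridine (2.5 equiv), CH2Cl2, −20 to 0 °C
Reagents that add atoms: none
Why: Proposed new method: outer-sphere one-electron oxidation of the 1,2-bis(4-alkoxyphenyl)cyclobutane unit should give a radical cation whose strained, doubly benzylic C2–C2'' bond is the weakest, so that the ortho-phenol oxygen O1 captures C2 from the backside in a 6-exo-tet closure as that bond breaks, the remaining 4-alkoxybenzyl radical at C2'' is oxidised by the second equivalent and captured by O1'' in the same way, C3 and C3'' are untouched, and inversion at C2 and C2'' (or, through free cations, thermodynamic control) places each aryl group equatorial and trans to its neighbour; the closest known reaction types are the aminium-salt radical-cation cleavage of arylcyclobutanes and the nucleophile-assisted oxidative ring opening of arylcyclopropanes.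

Step 8
Reactants: 12 (2S,3R)-7-(benzyloxy)-3-[(2S,3R)-5,7-bis(benzyloxy)-2-(4-benzyloxyphenyl)-4-oxochroman-3-yl]-2-(4-benzyloxyphenyl)chroman-4-one
Product: 13 (2S,3R)-3-[(2S,3R)-5,7-dihydroxy-2-(4-hydroxyphenyl)-4-oxochroman-3-yl]-7-hydroxy-2-(4-hydroxyphenyl)chroman-4-one
Conditions: H2 (1 atm), Pd/C (10%), EtOAc/MeOH, rt
Reagents that add atoms: none
Why: Hydrogenolysis of the five aryl benzyl ethers over palladium under neutral conditions should leave the ketones, the benzylic C2–O1 and C2''–O1'' bonds of the rings C and all four stereocentres untouched, since nothing in the medium can enolise C3 or open a ring C.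

Compound list
1 | 1-(4-benzyloxy-2-hydroxyphenyl)ethan-1-one (4'-benzyloxy-2'-hydroxyacetophenone) | CC(=O)c1ccc(OCc2ccccc2)cc1O | starting material
2 | 4-(benzyloxy)benzaldehyde | O=Cc1ccc(OCc2ccccc2)cc1 | starting material
3 | (±)-1-(4-benzyloxy-2-hydroxyphenyl)-3-(4-benzyloxyphenyl)-3-hydroxypropan-1-one (aldol adduct) | O=C(CC(O)c1ccc(OCc2ccccc2)cc1)c1ccc(OCc2ccccc2)cc1O | intermediate (not isolated)
4 | (E)-1-(4-benzyloxy-2-hydroxyphenyl)-3-(4-benzyloxyphenyl)prop-2-en-1-one | O=C(/C=C/c1ccc(OCc2ccccc2)cc1)c1ccc(OCc2ccccc2)cc1O | intermediate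
5 | 1-(2,4,6-trihydroxyphenyl)ethan-1-one (2',4',6'-trihydroxyacetophenone) | CC(=O)c1c(O)cc(O)cc1O | starting material
6 | 1-[2,4-bis(benzyloxy)-6-hydroxyphenyl]ethan-1-one | CC(=O)c1c(O)cc(OCc2ccccc2)cc1OCc1ccccc1 | intermediate
7 | 1-[2,4-bis(benzyloxy)-6-(methoxymethoxy)phenyl]ethan-1-one | CC(=O)c1c(OCOC)cc(OCc2ccccc2)cc1OCc1ccccc1 | intermediate
8 | (±)-1-[2,4-bis(benzyloxy)-6-(methoxymethoxy)phenyl]-3-(4-benzyloxyphenyl)-3-hydroxypropan-1-one (aldol adduct) | O=C(CC(O)c1ccc(OCc2ccccc2)cc1)c1c(OCOC)cc(OCc2ccccc2)cc1OCc1ccccc1 | intermediate (not isolated)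
9 | (E)-1-[2,4-bis(benzyloxy)-6-(methoxymethoxy)phenyl]-3-(4-benzyloxyphenyl)prop-2-en-1-one | O=C(/C=C/c1ccc(OCc2ccccc2)cc1)c1c(OCOC)cc(OCc2ccccc2)cc1OCc1ccccc1 | intermediate
10 | (4-benzyloxy-2-hydroxyphenyl){(1S,2S,3R,4R)-2-[2,4-bis(benzyloxy)-6-(methoxymethoxy)benzoyl]-3,4-bis(4-benzyloxyphenyl)cyclobutyl}methanone, all-trans | O=C(c1ccc(OCc2ccccc2)cc1O)[C@@H]1[C@@H](C(=O)c2c(OCOC)cc(OCc3ccccc3)cc2OCc2ccccc2)[C@H](c2ccc(OCc3ccccc3)cc2)[C@H]1c1ccc(OCc2ccccc2)cc1 | intermediate
11 | (4-benzyloxy-2-hydroxyphenyl){(1S,2S,3R,4R)-2-[2,4-bis(benzyloxy)-6-hydroxybenzoyl]-3,4-bis(4-benzyloxyphenyl)cyclobutyl}methanone, all-trans | O=C(c1ccc(OCc2ccccc2)cc1O)[C@@H]1[C@@H](C(=O)c2c(O)cc(OCc3ccccc3)cc2OCc2ccccc2)[C@H](c2ccc(OCc3ccccc3)cc2)[C@H]1c1ccc(OCc2ccccc2)cc1 | intermediate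
12 | (2S,3R)-7-(benzyloxy)-3-[(2S,3R)-5,7-bis(benzyloxy)-2-(4-benzyloxyphenyl)-4-oxochroman-3-yl]-2-(4-benzyloxyphenyl)chroman-4-one, both rings C 2,3-trans | O=C1c2ccc(OCc3ccccc3)cc2O[C@H](c2ccc(OCc3ccccc3)cc2)[C@H]1[C@H]1C(=O)c2c(OCc3ccccc3)cc(OCc3ccccc3)cc2O[C@@H]1c1ccc(OCc2ccccc2)cc1 | intermediate
13 | (2S,3R)-3-[(2S,3R)-5,7-dihydroxy-2-(4-hydroxyphenyl)-4-oxochroman-3-yl]-7-hydroxy-2-(4-hydroxyphenyl)chroman-4-one, the (2S,3R,2''S,3''R)-3,3''-biflavanone | O=C1c2ccc(O)cc2O[C@H](c2ccc(O)cc2)[C@H]1[C@H]1C(=O)c2c(O)cc(O)cc2O[C@@H]1c1ccc(O)cc1 | target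

Total step count: 8. Longest linear sequence: 7 steps (steps 2, 3, 4, 5, 6, 7 and 8, from 5).

Steps most likely to fail

Step 5. The chelated chalcone may couple with itself instead of with the ground-state enone, bonding may go head to tail, or the ligand may discriminate the enone faces poorly with this new partner class. Fallback, from 4 and 9 back to 10: the two chalcones would be irradiated together (blue LEDs, MeCN) with Ir[dF(CF3)ppy]2(dtbbpy)PF6 as a plain triplet sensitiser and no Lewis acid, 9 in excess. This is the known energy-transfer [2+2] dimerisation of chalcones, which favours the head-to-head all-trans cyclobutane. Run on the mixture, it should give the crossed adduct statistically and as a racemate, that is 10 together with its mirror image (4-benzyloxy-2-hydroxyphenyl){(1R,2R,3S,4S)-2-[2,4-bis(benzyloxy)-6-(methoxymethoxy)benzoyl]-3,4-bis(4-benzyloxyphenyl)cyclobutyl}methanone F1. Chromatography would remove homo-coupled material, and preparative HPLC on a chiral stationary phase would separate 10 from F1.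

Step 7. The radical cation may undergo cycloreversion (loss of C3–C3'' as well), or oxidation elsewhere in the molecule may outrun capture by the phenols. Fallback, from 4 and 9 back to 12 without a cyclobutane, using known chemistry only:
- Chalcone 4 would be cyclised by intramolecular oxa-Michael addition (NaOAc, EtOH, reflux) and the racemic flavanone resolved by preparative HPLC on a chiral stationary phase into (2S)-7-benzyloxy-2-(4-benzyloxyphenyl)chroman-4-one F2 and its antipode (2R)-7-benzyloxy-2-(4-benzyloxyphenyl)chroman-4-one F3, which is set aside.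
- Chalcone 9 would lose its MOM group (HCl, MeOH/THF) to give (E)-1-[2,4-bis(benzyloxy)-6-hydroxyphenyl]-3-(4-benzyloxyphenyl)prop-2-en-1-one F4. This would be cyclised and resolved in the same way into (2S)-5,7-bis(benzyloxy)-2-(4-benzyloxyphenyl)chroman-4-one F5 and its antipode (2R)-5,7-bis(benzyloxy)-2-(4-benzyloxyphenyl)chroman-4-one F6.
- The lithium enolate of F2 (LiN(SiMe3)2, THF, −78 °C) would be added to excess i-Pr2SiCl2 to give (2S)-7-benzyloxy-2-(4-benzyloxyphenyl)-4-[chloro(diisopropyl)silyloxy]-2H-chromene F7.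
- F7 with the lithium enolate of F5 would give the unsymmetrical silylene bis-enol ether diisopropyl{[(2S)-7-benzyloxy-2-(4-benzyloxyphenyl)-2H-chromen-4-yl]oxy}{[(2S)-5,7-bis(benzyloxy)-2-(4-benzyloxyphenyl)-2H-chromen-4-yl]oxy}silane F8.
- Oxidation of F8 with (NH4)2Ce(NO3)6 and NaHCO3 in MeCN/EtCN at −20 °C (oxidative enolate heterocoupling through a silicon tether, a known way to unsymmetrical 1,4-diketones) should form C3–C3'' anti to both C2-aryl groups and so give 12.

Step 8. Hydrogenolysis may also open a ring C at its benzylic C–O bond, reduce a ketone, or stop short of full debenzylation. Fallback, from 12 back to 13: non-reductive Lewis-acid dealkylation with BCl3 and pentamethylbenzene as cation scavenger in CH2Cl2 at −78 °C, which cleaves aryl benzyl ethers without hydrogen and so cannot hydrogenolyse the rings C (no new compound, F0).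

Further compounds
F1 | step 5 | (4-benzyloxy-2-hydroxyphenyl){(1R,2R,3S,4S)-2-[2,4-bis(benzyloxy)-6-(methoxymethoxy)benzoyl]-3,4-bis(4-benzyloxyphenyl)cyclobutyl}methanone (mirror image of 10) | O=C(c1ccc(OCc2ccccc2)cc1O)[C@H]1[C@H](C(=O)c2c(OCOC)cc(OCc3ccccc3)cc2OCc2ccccc2)[C@@H](c2ccc(OCc3ccccc3)cc2)[C@@H]1c1ccc(OCc2ccccc2)cc1
F2 | step 7 | (2S)-7-benzyloxy-2-(4-benzyloxyphenyl)chroman-4-one | O=C1c2ccc(OCc3ccccc3)cc2O[C@H](c2ccc(OCc3ccccc3)cc2)C1
F3 | step 7 | (2R)-7-benzyloxy-2-(4-benzyloxyphenyl)chroman-4-one | O=C1c2ccc(OCc3ccccc3)cc2O[C@@H](c2ccc(OCc3ccccc3)cc2)C1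
F4 | step 7 | (E)-1-[2,4-bis(benzyloxy)-6-hydroxyphenyl]-3-(4-benzyloxyphenyl)prop-2-en-1-one | O=C(/C=C/c1ccc(OCc2ccccc2)cc1)c1c(O)cc(OCc2ccccc2)cc1OCc1ccccc1
F5 | step 7 | (2S)-5,7-bis(benzyloxy)-2-(4-benzyloxyphenyl)chroman-4-one | O=C1c2c(OCc3ccccc3)cc(OCc3ccccc3)cc2O[C@H](c2ccc(OCc3ccccc3)cc2)C1
F6 | step 7 | (2R)-5,7-bis(benzyloxy)-2-(4-benzyloxyphenyl)chroman-4-one | O=C1c2c(OCc3ccccc3)cc(OCc3ccccc3)cc2O[C@@H](c2ccc(OCc3ccccc3)cc2)C1
F7 | step 7 | (2S)-7-benzyloxy-2-(4-benzyloxyphenyl)-4-[chloro(diisopropyl)silyloxy]-2H-chromene | CC(C)[Si](Cl)(C(C)C)OC1=C[C@@H](c2ccc(OCc3ccccc3)cc2)Oc2cc(OCc3ccccc3)ccc21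
F8 | step 7 | diisopropyl{[(2S)-7-benzyloxy-2-(4-benzyloxyphenyl)-2H-chromen-4-yl]oxy}{[(2S)-5,7-bis(benzyloxy)-2-(4-benzyloxyphenyl)-2H-chromen-4-yl]oxy}silane | CC(C)[Si](C(C)C)(OC1=C[C@@H](c2ccc(OCc3ccccc3)cc2)Oc2cc(OCc3ccccc3)ccc21)OC1=C[C@@H](c2ccc(OCc3ccccc3)cc2)Oc2cc(OCc3ccccc3)cc(OCc3ccccc3)c21
F0 | step 8 | none | none
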